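Count the age of the Z, not of the flask.

common to all: D 25 mM (held)
- south: Z 0.20 M; G 1 equiv; run made earlier
- east: Z 0.28 M; G 1 equiv; run made earlier
- south-east: Z 0.44 M; G 1 equiv; run made earlier
- north-east: Z 0.20 M; G 1.5 equiv; run made earlier
- theta: Z 0.20 M (fed, over 6.0 d); G 1.00 equiv; all else is in the flask from the start; the feed brings no volume worth counting; time 8.0 d
- beta: Z 0.20 M; G 1.00 equiv (fed, over 6.0 d); all else is in the flask from the start; the feed brings no volume worth counting; time 8.0 d
- gamma: Z 0.20 M; G 1.00 equiv; everything together at the start; time 8.0 d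

| run | time / d | L / % | Q / % |
|---|---|---|---|
| south | 0.625 | 8.3 | 3.7 |
| south | 1.67 | 10.3 | 15.4 |
| south | 3.00 | 8.9 | 29.9 |
| south | 5.00 | 6.5 | 47.0 |
| east | 0.625 | 8.4 | 3.9 |
| east | 1.67 | 10.2 | 15.3 |
| east | 3.00 | 9.4 | 29.4 |
| east | 5.00 | 6.7 | 47.1 |
| south-east | 0.625 | 8.7 | 3.9 |
| south-east | 1.67 | 10.4 | 15.1 |
| south-east | 3.00 | 8.9 | 29.4 |
| south-east | 5.00 | 6.4 | 46.7 |
| north-east | 0.625 | 8.6 | 3.9 |
| north-east | 1.67 | 10.4 | 15.5 |
| north-east | 3.00 | 9.2 | 29.9 |
| north-east | 5.00 | 7.3 | 46.8 |

(scatter of a reading: 0.3 percentage points)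

- the flask that comes out highest in share of L in L plus Q, or "all alike" when all lie within 1.5 percentage points (theta / beta / gamma / all alike)
- share of L in L plus Q at the end, theta
- share of L in L plus Q at the end, beta
- share of L in L plus Q at the end, gamma

- at the start none of D is in solution

With Z at 0.20 M and at 0.44 M, Q at 5.00 d reads 47.0 % and 46.7 % of the charge, so you may take Z as pseudo-first-order and treat a flask fed with Z as a sum of small batches, each running on its own clock. For theta that gives a = 5.00 d, where a is the mean age of the Z, the sampling time less half the feed time. Read theta as the south run at that age: L 6.5 % and Q 47.0 %, a share L/(L+Q) of 12.1 %. In gamma and beta the Z is in from the start, so its age is the full 8.0 d, and the south share falls with age up to its last reading, from 22.9 % at 3.00 d to 12.1 %, so you carry that fall on past the readings as an estimate and put theta above them.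

The forecast, reasoning that “feeding Z leaves younger material at 8 d”, gives theta as highest, with 13.1 % for theta, 6.5 % for beta and 6.3 % for gamma; its theta stands above your 12.1 %.

The flasks give theta as highest: 13.4 % for theta, 6.47 % for beta, 6.47 % for gamma.

    Z + E ⇌ L (K = 14.0 M⁻¹, k = 1.58 × 10⁻⁴ M⁻¹ s⁻¹)
    G + E ⇌ X (K = 88.0 M⁻¹, k = 2.65 × 10⁻⁴ M⁻¹ s⁻¹)
    D ⇌ E, rate k3*(csat - [E]) (kL = 0.00424 s⁻¹)
    Z ⇌ J (K = 0.206, k = 6.89 × 10⁻⁵ s⁻¹)
    L → Q (k = 1.26 × 10⁻⁵ s⁻¹)

At 8.00 d theta holds L 6.99 % and Q 45.3 %, close to the 6.5 % and 47.0 % that a = 5.00 d pointed to, with L higher and Q lower, so the reading at age a lies 1.3 percentage points under theta's share.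

Charge theta's recipe with 0.34 M of Z instead: a holds no concentration, so it stays 5.00 d, and the south-east run, made at 0.44 M, reads a share of 12.1 % at that age. The computed neighbour gives 13.4 %, with L 6.99 % and Q 45.2 %.

Readings and results are simulated from invented constants; noise was put on by code.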